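| flask | electrophile | nucleophile | remark | time |
|---|---|---|---|---|
| cedar | 20 mM | 11 mM | run made earlier |  |
| elm | 20 mM | 18 mM | run made earlier |  |
| noon | 20 mM | 16.0 mM |  | 10 min |
| dusk | 20 mM | 24.0 mM |  | 10 min |

| run | time / min | electrophile / % | target / % |
|---|---|---|---|
| cedar | 0.500 | 93 | 6 |
| cedar | 1.00 | 89 | 7 |
| cedar | 1.50 | 85 | 9 |
| cedar | 2.50 | 82 | 13 |
| cedar | 4.00 | 77 | 23 |
| cedar | 8.00 | 68 | 23 |
| elm | 0.500 | 94 | 8 |
| elm | 1.33 | 84 | 19 |
| elm | 2.50 | 73 | 25 |
| elm | 4.00 | 69 | 37 |
| elm | 5.00 | 60 | 37 |
| elm | 8.00 | 54 | 45 |

(standard deviation of a reading: 2 percentage points)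

- what has gone from electrophile into another species counts as reacted, even if it can come back

- part of the electrophile that has reacted at the end, noon
- part of the electrophile that has reacted at the end, dusk
- what raising the concentration of nucleophile from its lowest to its highest value here does to the part of the electrophile that has reacted (changes below 5 percentage points count as none) (it falls / no change / it rises)

At the last reading, 8.00 min, cedar has lost 32.0% of its electrophile and elm 46.0%. Let f be the fraction of electrophile lost and n the nucleophile charged over the electrophile charged. A first estimate, one nucleophile per electrophile, puts the end at f = n, which is 0.550 for cedar and 0.900 for elm.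

But f stands at 0.582 of n in cedar and 0.511 of n in elm, and cedar's target reads 23% at 4.00 min and 23% at 8.00 min. So the better estimate lets each electrophile lost take two nucleophile, with nucleophile the limiting reagent and a mark at f = n/2: 40.0% for noon, 60.0% for dusk. That mark is no ceiling: cedar's reading of 32.0% lost already stands above its own mark of 27.5%.

The objection is that such a mark carries no time, and 10 min may fall short of it. Integrating a loss rate proportional to (1 − f)(n − 2f) gives, with E the electrophile charged:

f = n(R − 1) / (2R − n), where R = exp[(2 − n)·k·E·t]

The readings at 2.50 min give k:

cedar: 0.0119 mM⁻¹ min⁻¹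

elm: 0.0109 mM⁻¹ min⁻¹

Their mean, 0.0114 mM⁻¹ min⁻¹, is the two-for-one constant: the rate constant of electrophile loss when each electrophile lost takes two nucleophile.

noon: f = 38.4%

dusk: f = 55.7%

A last doubt remains. Run to 8.00 min, the formula gives 26.1% for cedar and 41.5% for elm, less than the electrophile lost, with a scatter of 2 percentage points. So both reckoned values may lie some points low, while the rise from noon to dusk, 17 points, clears the 5 points mark.

The forecast, higher than this reckoning, gives 47% (41% to 53%) for noon, 61% (53% to 69%) for dusk, and it rises, holding that “More nucleophile clearly raises conversion”.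

The flask gives 41.6% for noon and 57.4% for dusk, and it rises by 16 points.

    nucleophile + acid set free ⇌ protonated nucleophile, settled at all times (K = 25000 M⁻¹)
    electrophile + acid set free ⇌ idle adduct, settled at all times (K = 130 M⁻¹)
    electrophile + nucleophile → acid set free + target (k = 0.190 M⁻¹ s⁻¹)

At 1.67 min in noon, the half-life of nucleophile by the step to target is 3.8 min against 7.4 min for electrophile, half, and 85% of that step's turnover up to 10 min is done by 5.00 min. At the end noon holds 39.4% target against 38.4% reckoned with 0.0114 mM⁻¹ min⁻¹, beside 2.20% idle adduct. The neighbour flask with 8.0 mM of electrophile has n = 2.00, where the formula becomes f = 2kEt/(1 + 2kEt), which gives 64.6%, and that flask holds 64.6% target.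

All runs are simulated on assumed constants, noise included.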